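The numbers in the tables were generated by integration with constants of no real substance.

A millimolar-day is the unit to count in here: the flask at its latest time holds 37.5 mM·d of catalyst-time, meaning c(free catalyst) multiplied by the time stood. The isomer of the product lags the target in the earlier runs and comes sooner with more free catalyst, as a pseudo-first-order step from target would, so the share of isomer in isomer plus target is read here against catalyst-time.

| flask | starting material | reagent | free catalyst | second catalyst | remark | time |
|---|---|---|---|---|---|---|
| north-east | 0.092 M | 0.092 M | 1.7 mM | 0.15 mM | run made earlier |  |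
| north | 0.092 M | 0.092 M | 3.8 mM | 0.15 mM | run made earlier |  |
| north-west | 0.18 M | 0.092 M | 2.5 mM | 0.15 mM | run made earlier |  |
| flask | 0.092 M | 0.0920 M | 2.5 mM | 0.15 mM |  | 15 d |

| run | time / d | isomer of the product / % | target / % |
|---|---|---|---|
| north-east | 0.625 | 0.3 | 4.3 |
| north-east | 1.25 | 2.0 | 8.5 |
| north-east | 2.08 | 4.9 | 12.7 |
| north-east | 3.00 | 7.3 | 14.6 |
| north-east | 5.00 | 14.5 | 16.2 |
| north-east | 10.0 | 26.1 | 16.8 |
| north | 0.625 | 1.4 | 4.8 |
| north | 1.25 | 4.2 | 8.0 |
| north | 2.08 | 8.4 | 11.1 |
| north | 3.00 | 13.1 | 11.7 |
| north | 5.00 | 20.8 | 13.9 |
| north | 10.0 | 30.3 | 15.9 |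
| north-west | 0.833 | 0.7 | 4.3 |
| north-west | 2.50 | 5.2 | 9.0 |
| north-west | 4.00 | 9.5 | 9.8 |
| north-west | 6.00 | 14.2 | 10.6 |
| north-west | 10.0 | 19.6 | 11.6 |

(readings scatter by 0.3 percentage points)



- share of isomer of the product in isomer of the product plus target at 6.0 h
- share of isomer of the product in isomer of the product plus target at 15 d
- which of isomer of the product and target there is more of at 15 d

At the start, at 6.0 h, the flask has 0.625 mM·d, less than the first north-east point at 1.06 mM·d. That point shows a share of 6.52%, but its isomer reading of 0.3% is no larger than the scatter of 0.3 percentage points, so scaling in proportion gives a rough 3.84%.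

In the middle, the north and north-east runs fall together: the north run at 4.75 mM·d reads 34.4%, and the north-east run at 5.10 mM·d reads 33.3%. The north-west run, with about twice the starting material, reads 62.8% at 25.0 mM·d, less than a share in proportion to catalyst-time, though that run differs in its charge of starting material as well.

For the end, the north run at 10.0 d has 38.0 mM·d, nearly the flask's 37.5 mM·d, and reads 65.6%. My reckoning therefore takes that share for the flask at 15 d, with more isomer than target.

The forecast gave 4%, 66% and isomer of the product in the lead: “The isomer leads.” The flask gives 4.80% at the early time, above my 3.84%, and 66.3% at the end, with 33.1% of isomer against 16.8% of target.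

    starting material + free catalyst ⇌ free catalyst + open intermediate (K = 2.80, k = 31.0 M⁻¹ h⁻¹)
    second catalyst + open intermediate ⇌ catalyst intermediate (K = 180 M⁻¹, k = 310 M⁻¹ h⁻¹)
    reagent + catalyst intermediate ⇌ second catalyst + target (K = 0.0660, k = 58.0 M⁻¹ h⁻¹)
    target + free catalyst ⇌ isomer of the product + free catalyst, rate k4*[free catalyst]*[target] forward; the back reaction follows from the equilibrium constant (K = 2.10, k = 8.50 M⁻¹ h⁻¹)

At 37.5 mM·d the flask's 66.3% lies close to the 65.6% read from the north run at 38.0 mM·d, although the two differ in free catalyst and in time. The way back from isomer of the product to target is the largest single effect on this share: with that step struck out, the flask gives 93.1% instead of 66.3%. The neighbouring flask charged with 0.037 M of starting material also holds 37.5 mM·d of catalyst-time at its end, and its share is 66.9%.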